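Assumption: the target has no stereocentre and no chirality axis, so there is no enantiomer to select. It is made as the free bis(hydrogen sulfate) drawn in the SMILES.

## Retrosynthetic overview
1. 5 ⇒ 3 (hispidulin): cut the two S–O bonds. The 7-OH and 4'-OH are sulfated last, and the chelated 5-OH needs no protection.
2. 3 ⇒ 2 + MeOH: this is the key disconnection, the aryl C6–OMe carbon–oxygen bond, made by carbene-type O–H insertion with loss of PhI.
3. 2 ⇒ 1 (apigenin) + PhI(OAc)2: C6–H becomes a bond from C6 to trivalent iodine, between the two ring A hydroxyls.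
4. Rings: none is built. Rings A, C and B arrive intact in apigenin, and no protecting group is used.

## Route

Step 1
Reactants: 1 apigenin
Product: 2 5-hydroxy-2-(4-hydroxyphenyl)-4-oxo-6-(phenyliodonio)-4H-chromen-7-olate (zwitterion with PhI+ on C6 and O− on C7)
Conditions: PhI(OAc)2 (1.05 equiv), DMF, 0 °C to rt, dark, 3 h; pour into ice-water, filter, wash with Et2O
Reagents that add atoms: (diacetoxyiodo)benzene, CC(=O)OI(OC(C)=O)c1ccccc1
Why: This is aryliodonium phenolate (iodonium ylide) formation by ligand exchange at trivalent iodine and electrophilic C-substitution, as established for 2,4-dihydroxyacetophenones, 4-hydroxycoumarins and cyclic 1,3-diketones; the 5-OH···O=C4 chelate fixes enol character in C6=C7, so the carbon between the two hydroxyls is attacked (the same site as in iodination of 5-hydroxy-7-alkoxyflavones), the cationic iodine blocks a second substitution, and the ring B phenol, para to the electron-poor pyrone, is not oxidised at this temperature.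

Step 2
Reactants: 2 6-(phenyliodonio)apigenin-7-olate
Product: 3 hispidulin (5,7,4'-trihydroxy-6-methoxyflavone)
Conditions: Rh2(OAc)4 (2 mol %), MeOH (0.05 M), N2, dark, 40 °C, 4 h
Reagents that add atoms: methanol, CO
Why: Proposed new method: dirhodium-catalysed O–H insertion of methanol into an aromatic iodonium phenolate, forming an aryl C–O bond; C6 of 2 is an ylide carbon flanked by two oxygen-bearing carbons (a cyclic β-dicarbonyl iodonium ylide in its keto resonance form), so it binds the free axial site of Rh2(OAc)4, iodobenzene departs as an excellent leaving group, and the electrophilic rhodium-bound quinoid carbene (ring A as a 5-hydroxy-7-oxo dienone) is trapped by solvent methanol to give an oxonium ylide whose proton shift restores the aromatic ring with OMe on C6; divalent rhodium does not insert into the phenyl–iodine bond, so phenyl transfer is not expected, the step is redox-neutral so no oxidant remains to attack the electron-rich product, and the neutral medium cannot open ring C and exchange C6 with C8; the closest known reaction types are the Rh2(OAc)4- or copper-catalysed O–H insertion of β-dicarbonyl iodonium ylides into alcohols and the rhodium-catalysed O–H insertion of ortho-quinone diazides to catechol monoethers, neither of which has been shown for an iodonium phenolate of a polyphenolic flavone.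

Step 3
Reactants: 3 hispidulin
Product: 5 hispidulin 7,4'-disulfate, via bis(pyridinium) salt 4 (not isolated)
Conditions: SO3·pyridine (2.6 equiv), pyridine, rt to 40 °C, 12 h; H2O, 0 °C; Sephadex LH-20 (MeOH–H2O), eluate straight onto Dowex 50WX8 (H+ form), H2O, 4 °C; freeze-dry, store at −20 °C
Reagents that add atoms: sulfur trioxide–pyridine complex, O=S(=O)([O-])[n+]1ccccc1
Why: This is O-sulfation of phenols with an amine–SO3 complex: the acidic 7-OH and 4'-OH attack sulfur, the 5-OH stays free because it is hydrogen-bonded to C4=O and flanked by OMe, and cold cation exchange replaces pyridinium by H+ before the aryl sulfates can hydrolyse.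

## Compound list
1 | apigenin (5,7-dihydroxy-2-(4-hydroxyphenyl)-4H-chromen-4-one) | O=c1cc(-c2ccc(O)cc2)oc2cc(O)cc(O)c12 | starting material
2 | 5-hydroxy-2-(4-hydroxyphenyl)-4-oxo-6-(phenyliodonio)-4H-chromen-7-olate | O=c1cc(-c2ccc(O)cc2)oc2cc([O-])c([I+]c3ccccc3)c(O)c12 | intermediate
3 | hispidulin (5,7-dihydroxy-2-(4-hydroxyphenyl)-6-methoxy-4H-chromen-4-one) | COc1c(O)cc2oc(-c3ccc(O)cc3)cc(=O)c2c1O | intermediate
4 | hispidulin 7,4'-disulfate bis(pyridinium) salt | COc1c(OS(=O)(=O)[O-])cc2oc(-c3ccc(OS(=O)(=O)[O-])cc3)cc(=O)c2c1O.c1cc[nH+]cc1.c1cc[nH+]cc1 | intermediate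
5 | hispidulin 7,4'-disulfate (free acid, achiral) | COc1c(OS(=O)(=O)O)cc2oc(-c3ccc(OS(=O)(=O)O)cc3)cc(=O)c2c1O | target

## Step count and risks
Total step count: 3. Longest linear sequence: 3.

**Most likely to fail: step 2, the new step.**
- Failure modes:
  - Hydride transfer from methanol to the carbene would return apigenin.
  - Thermal phenyl migration from iodine to the 7-oxygen could compete.
  - The catalyst may simply not engage the aromatic zwitterion.
- The fallback uses known chemistry, sets out from 2 and keeps the C6 regiochemistry already secured.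
- KI and AcOH in DMF at 90 °C protonate the 7-oxygen, so the phenyl shift cannot compete. The diaryliodonium iodide then collapses thermally in the classical way.
- This gives 6-iodoapigenin F1 whichever aryl group the iodide attacks.
- Ullmann-type copper-mediated methanolysis (NaOMe, CuBr, MeOH–DMF, 100 °C), the method used on unprotected halo-5,7-dihydroxyflavones, then comes back to the route at 3.
- Because this medium is strongly basic, HMBC from the 5-OH proton must confirm that the methoxyl is on C6 and not on C8.

**Second: step 1.**
- Failure modes: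
  - Attack may occur at C8 instead of C6.
  - Ring B may be oxidised.
  - The neutral flavone may react too slowly.
- The fallback gives up direct C–H functionalisation of free apigenin, sets out from 1 and comes back at 3, bypassing steps 1 and 2.
- BnBr (2.2 equiv) and K2CO3 in DMF at 60 °C give 7,4'-di-O-benzylapigenin F2, leaving the chelated 5-OH free.
- NIS in DMF at rt gives 7,4'-di-O-benzyl-6-iodoapigenin F3, with the known C6 selectivity of 5-hydroxy-7-alkoxyflavones.
- BnBr and K2CO3 in DMF at 80 °C give 5,7,4'-tri-O-benzyl-6-iodoapigenin F4, which can no longer isomerise through ring C opening.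
- CuI, 1,10-phenanthroline and Cs2CO3 in MeOH–toluene at 110 °C give 5,7,4'-tri-O-benzylhispidulin F5.
- H2 over Pd/C in EtOAc–MeOH then gives 3.

**Third: step 3.**
- Failure modes:
  - Mixtures of mono- and disulfates may form.
  - Sulfuric acid from excess reagent may carry over.
  - The free acid may hydrolyse autocatalytically during isolation.
- The fallback changes to protected sulfate diesters that can be purified on silica. It sets out from 3.
- 2,2,2-Trichloroethyl chlorosulfate, Et3N and DMAP in THF give hispidulin 7,4'-bis(2,2,2-trichloroethyl sulfate) F6.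
- Zn and HCO2NH4 in MeOH at rt remove both trichloroethyl groups by reductive elimination, giving hispidulin 7,4'-disulfate diammonium salt F7, free of inorganic sulfate.
- The same cold H+ resin passage comes back to the route at 5.

## Further compounds
F1 | step 2 | 6-iodoapigenin | O=c1cc(-c2ccc(O)cc2)oc2cc(O)c(I)c(O)c12
F2 | step 1 | 7,4'-di-O-benzylapigenin | O=c1cc(-c2ccc(OCc3ccccc3)cc2)oc2cc(OCc3ccccc3)cc(O)c12
F3 | step 1 | 7,4'-di-O-benzyl-6-iodoapigenin | O=c1cc(-c2ccc(OCc3ccccc3)cc2)oc2cc(OCc3ccccc3)c(I)c(O)c12
F4 | step 1 | 5,7,4'-tri-O-benzyl-6-iodoapigenin | O=c1cc(-c2ccc(OCc3ccccc3)cc2)oc2cc(OCc3ccccc3)c(I)c(OCc3ccccc3)c12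
F5 | step 1 | 5,7,4'-tri-O-benzylhispidulin | COc1c(OCc2ccccc2)cc2oc(-c3ccc(OCc4ccccc4)cc3)cc(=O)c2c1OCc1ccccc1
F6 | step 3 | hispidulin 7,4'-bis(2,2,2-trichloroethyl sulfate) | COc1c(OS(=O)(=O)OCC(Cl)(Cl)Cl)cc2oc(-c3ccc(OS(=O)(=O)OCC(Cl)(Cl)Cl)cc3)cc(=O)c2c1O
F7 | step 3 | hispidulin 7,4'-disulfate diammonium salt | COc1c(OS(=O)(=O)[O-])cc2oc(-c3ccc(OS(=O)(=O)[O-])cc3)cc(=O)c2c1O.[NH4+].[NH4+]
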